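Assumptions (remarks on the chemistry):
- Germacrane numbering is used throughout: C1 (furanone C=O), C2, C3 (furanone C–O), C4 (bears C15H2OH), C5, C6 (lactone O), C7, C8 (ester O), C9, C10 (bears methyl C14 and the ring O), C11–C13 (α-methylene lactone carbons). "7,8-syn/anti" refers to O8 and C6 in the zigzag C9–C8–C7–C11; the target is 7,8-syn.
- The Barbier addition of step 12 is assumed to pass through the closed chair transition state and to give the 7,8-anti (8S) alcohol; the route is built on this and inverts C8 in step 15.

## Analysis of the target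

The target is a furanoheliangolide. A ten-membered carbocycle (C1–C10, ring B) is bridged by an oxygen between C3 and C10, which makes a 3(2H)-furanone (ring A: O, C3, C2, C1, C10 with C1=O and C2=C3). Ring B is fused at C6–C7 to an α-methylene-γ-butyrolactone (ring C: C6, O, C12, C11, C7). C8 carries a methacrylate and C4 a hydroxymethyl group.

Rings A and B form an 11-oxabicyclo[6.2.1]undecadienone in which C2=C3 is E and C4=C5 is Z with respect to the ten-membered ring, so the medium ring is strained and holds a cross-conjugated dienone.

There are four stereocentres. C6 (R), C7 (R) and C8 (R) are contiguous, with a 6,7-trans lactone and O8 syn to C6. C10 (R) is a remote quaternary centre; nothing in the ring relays it to the triad, so two independent sources of chirality are needed.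

Sensitive groups are two acrylate-type Michael acceptors (α-methylene lactone, methacrylate), the vinylogous ester, the allylic alcohol, and a γ-lactone that can migrate to O8 under base.

The hard parts are closing the medium ring across flat sp2 centres with the Z-C4=C5 bond in place, and placing O8 opposite to what a chair allylation delivers.

The feature that invites the strategy: C1/C3 are a masked 1,3-diketone, C3 is at the acid oxidation level, and C3 lies five bonds from O8 (C3–C4=C5–C6–C7–C8–O8). Parked on O8, C3 is the carbonyl of a seven-membered (Z)-enoate lactone. The C2–C3 bond of the target is then the result of an O8→C2 acyl shift that expands this lactone into the ten-membered carbocycle.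

## Retrosynthetic reasoning

**29 ⇒ 28 ⇒ 26.** The C15 silyl ether is removed last. The methacrylate (from 27) is attached to C8 with inversion (Mitsunobu), because the alcohol 26 that the route delivers is the 8S epimer. The esterification therefore also corrects C8 and costs no extra step.

**26 ⇒ 23 (key disconnection).** The bonds C2–C3 and C3–O(C10) of the furanone are cut and C3 is reconnected to O8. The precursor 23 is a fused 5/7 bis-lactone with an open side chain: no medium ring, no bridge, and the Z geometry of C4=C5 is enforced by the seven-membered ring. Forward, the methyl ketone enolate (C2) must attack the ε-lactone carbonyl C3 through a seven-membered transition state. Expulsion of O8 then gives the ten-membered 1,3-diketone 25, which acid closes to the furanone.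

**23 ⇒ 22.** The lactone bond C3–O8 and the bond C3–C4 are cut together: C3 is introduced as a one-carbon unit by carbonylative lactonization of the (Z)-alkenyl iodide onto the C8 hydroxyl. This avoids a separate acid fragment and a second metathesis.

**22 ⇒ 21 + 11.** The C7–C8 bond is cut (Barbier allylation). The bromolactone 21 brings C6 and directs C7 (attack anti to the C6 substituent, giving the trans lactone). The aldehyde 11 brings C10. The α-methylene lactone is formed in the same step.

**21 ⇒ 20 ⇒ 18 + 19.** The butenolide double bond C7=C11 is cut (ring-closing metathesis of the acrylate ester 20). The other alkene of 18 is a trisubstituted iodoalkene and cannot compete, so the two π systems on C6 are differentiated.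

**18 ⇒ 16 ⇒ 15 ⇒ 12 + 13.** The Z-iodoalkene comes from the alkyne by hydroxyl-directed trans-hydroalumination and iodination. C6 comes from kinetic resolution of the racemic enynol 15, itself the adduct of 12 and 13.

**11 ⇒ 9 ⇒ 7 ⇒ 6 ⇒ 5 ⇒ 2 + 3 ⇒ 1.** The aldehyde carbon C8 is unmasked from an allyl group. The quaternary C10 is set by alkylation of the lactic acid-derived dioxolanone 2 with 3 (self-regeneration of the stereocentre). The acetyl group C1–C2 comes from the acyl carbon through the Weinreb amide.

## Alternatives that were turned down

**Alternative 1: (textbook) C7–C8 macrocyclization on a finished furanone.** The forward key step would be an intramolecular Barbier allylation of aldehyde–bromolactone A1, followed by esterification. It was turned down for these reasons: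
- The C–C bond-forming step must close the nine-membered oxacycle from an open chain against the flat, rigid furanone–diene unit, so entropy and strain are paid together under reductive conditions that also allow dimerization.
- A1 contains the (Z)-C4=C5 dienone as an acyclic, isomerizable unit and a vinylogously acidic C6–H.
- C7 and C8 would be set transannularly without a reliable model.
- Making A1 needs a separate furanone acylation, a C3–C4 coupling and a bromolactone synthesis, which is longer than the present route for a riskier closure.

**Alternative 2: C3–O bond last, by transannular cyclization.** The forward key step would be a 5-endo-dig addition of O10 to the ynone of the ten-membered ring A2 (Ph3PAuNTf2 or base). It was turned down for these reasons: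
- The step forms only a C–O bond and no stereocentre.
- The difficulty is moved into A2, a cyclodecenynone that must hold the linear C1–C2≡C3–C4 unit, the Z-alkene and the trans-lactone in one ten-membered ring.
- The macrocyclization that makes A2 is again an open-chain medium-ring closure and becomes the real key step.
- Extra redox steps are needed to reach the ynone.

**Alternative 3: C9–C10 bond by dearomatization.** The forward key step would be a Lewis acid-promoted C-alkylation of the 2-methyl-3-silyloxyfuran in A3 at C10 by the terminal C8–C9 epoxide. This would close the nine-membered oxacycle, set C10 and unveil the C8 hydroxyl. It was turned down for these reasons: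
- A weak π-nucleophile must open an activated epoxide at the primary carbon in a nine-membered closure; hydride shift (Meinwald rearrangement), O-alkylation and intermolecular reaction are all faster processes.
- The face of C10 would be controlled only by ring conformation.
- A3 already holds every other stereocentre and an acid-labile siloxyfuran diene, so the precursor is hardly simpler than the product.

Key step: step 14

## Route

Step 1
Reactants: 1 (S)-lactic acid
Product: 2 (2S,5S)-2-tert-butyl-5-methyl-1,3-dioxolan-4-one
Conditions: t-BuCHO, TsOH (cat.), pentane, reflux, water separator; crystallization of the cis isomer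
Reagents that add atoms: pivalaldehyde, CC(C)(C)C=O
Why: Acid-catalysed acetalization of the α-hydroxy acid; the cis acetal is the thermodynamic product and should be purified by crystallization, its acetal centre being set by the lactate centre.

Step 2
Reactants: 2 (2S,5S)-2-tert-butyl-5-methyl-1,3-dioxolan-4-one; 3 allyl bromide
Product: 5 (2S,5R)-5-allyl-2-tert-butyl-5-methyl-1,3-dioxolan-4-one, via lithium enolate 4 (not isolated)
Conditions: LiN(iPr)2, THF, −78 °C; then 3, −78 → −30 °C
Reagents that add atoms: none
Why: Enolate alkylation with self-regeneration of the stereocentre: the planar enolate is attacked anti to the tert-butyl group, so allyl takes the place of the former hydrogen and the future C10 is set as R.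

Step 3
Reactants: 5 (2S,5R)-5-allyl-2-tert-butyl-5-methyl-1,3-dioxolan-4-one
Product: 6 (R)-2-hydroxy-N-methoxy-N,2-dimethylpent-4-enamide
Conditions: MeNH(OMe)·HCl, i-PrMgCl, THF, −20 → 0 °C
Reagents that add atoms: N,O-dimethylhydroxylamine hydrochloride, CNOC.Cl
Why: Aminolysis of the activated lactone-type carbonyl by the magnesium amide; the ring opens and the hemiacetal loses pivalaldehyde, which gives the Weinreb amide without touching the quaternary centre.

Step 4
Reactants: 6 (R)-2-hydroxy-N-methoxy-N,2-dimethylpent-4-enamide
Product: 7 (R)-N-methoxy-N,2-dimethyl-2-(triethylsilyloxy)pent-4-enamide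
Conditions: Et3SiOTf, 2,6-lutidine, CH2Cl2, 0 °C
Reagents that add atoms: triethylsilyl trifluoromethanesulfonate, CC[Si](CC)(CC)OS(=O)(=O)C(F)(F)F
Why: Silylation of the tertiary alcohol with a silyl triflate; it is done at the amide stage because an amide is not enolized by the triflate/base pair.

Step 5
Reactants: 7 (R)-N-methoxy-N,2-dimethyl-2-(triethylsilyloxy)pent-4-enamide
Product: 9 (R)-3-methyl-3-(triethylsilyloxy)hex-5-en-2-one, via magnesium chelate 8 (not isolated)
Conditions: MeMgBr, THF, 0 °C; aq. NH4Cl
Reagents that add atoms: methylmagnesium bromide, C[Mg]Br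
Why: Weinreb ketone synthesis: the chelated tetrahedral adduct survives until work-up, so the methyl ketone (C1, C2) forms without over-addition.

Step 6
Reactants: 9 (R)-3-methyl-3-(triethylsilyloxy)hex-5-en-2-one
Product: 11 (R)-3-methyl-4-oxo-3-(triethylsilyloxy)pentanal, via ozonide 10 (not isolated)
Conditions: O3, CH2Cl2, −78 °C; then PPh3, −78 °C → rt
Reagents that add atoms: ozone, [O-][O+]=O
Why: Ozonolysis of the terminal alkene with reductive work-up; ketone and silyl ether are inert, and the β-silyloxy aldehyde should be used without storage.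

Step 7
Reactants: 12 acrolein; 13 tert-butyldiphenyl(prop-2-yn-1-yloxy)silane
Product: 15 rac-6-(tert-butyldiphenylsilyloxy)hex-1-en-4-yn-3-ol, via lithium acetylide 14 (not isolated)
Conditions: n-BuLi, THF, −78 °C; then 12, −78 °C; aq. NH4Cl
Reagents that add atoms: none
Why: 1,2-Addition of a lithium acetylide to the enal; the hard nucleophile should add to the carbonyl and not in the conjugate sense.

Step 8
Reactants: 15 rac-6-(tert-butyldiphenylsilyloxy)hex-1-en-4-yn-3-ol
Product: 16 (S)-6-(tert-butyldiphenylsilyloxy)hex-1-en-4-yn-3-ol
Conditions: Ti(OiPr)4, L-(+)-diisopropyl tartrate, t-BuOOH (0.6 equiv), 4 Å molecular sieves, CH2Cl2, −20 °C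
Reagents that add atoms: none
Why: Sharpless kinetic resolution of a secondary allylic alcohol: only the vinyl group can be epoxidised, and with the L-(+)-tartrate the (R)-alcohol should react fast while the (S)-alcohol (future C6) is recovered.

Step 9
Reactants: 16 (S)-6-(tert-butyldiphenylsilyloxy)hex-1-en-4-yn-3-ol
Product: 18 (3S,4Z)-6-(tert-butyldiphenylsilyloxy)-5-iodohexa-1,4-dien-3-ol, via cyclic sodium alkenylaluminate 17 (not isolated)
Conditions: NaAlH2(OCH2CH2OMe)2, THF, 0 °C; EtOAc; then I2, −78 → 0 °C
Reagents that add atoms: iodine, II
Why: Hydroxyl-directed trans-hydroalumination of the propargylic alcohol places aluminium on the distal carbon (C4) cis to the carbinol carbon, and iodination with retention gives the Z-iodoalkene in which iodine and C6 are cis.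

Step 10
Reactants: 18 (3S,4Z)-6-(tert-butyldiphenylsilyloxy)-5-iodohexa-1,4-dien-3-ol; 19 2-(bromomethyl)acrylic acid
Product: 20 (3S,4Z)-6-(tert-butyldiphenylsilyloxy)-5-iodohexa-1,4-dien-3-yl 2-(bromomethyl)acrylate
Conditions: N,N'-diisopropylcarbodiimide, DMAP (cat.), CH2Cl2, 0 °C
Reagents that add atoms: none
Why: Carbodiimide (Steglich-type) esterification of the secondary alcohol at low temperature with little DMAP, so that the allylic bromide is not displaced; the C–O bond at C6 is not touched.

Step 11
Reactants: 20 (3S,4Z)-6-(tert-butyldiphenylsilyloxy)-5-iodohexa-1,4-dien-3-yl 2-(bromomethyl)acrylate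
Product: 21 (S)-3-(bromomethyl)-5-[(Z)-3-(tert-butyldiphenylsilyloxy)-2-iodoprop-1-en-1-yl]furan-2(5H)-one
Conditions: second-generation Grubbs catalyst (5 mol%), CH2Cl2, 40 °C
Reagents that add atoms: none
Why: Ring-closing metathesis of the vinyl group with the acrylate alkene forms the butenolide (C7=C11) and releases ethylene; the trisubstituted iodoalkene is inert and the neutral conditions should not racemize the γ-centre.

Step 12
Reactants: 21 (S)-3-(bromomethyl)-5-[(Z)-3-(tert-butyldiphenylsilyloxy)-2-iodoprop-1-en-1-yl]furan-2(5H)-one; 11 (R)-3-methyl-4-oxo-3-(triethylsilyloxy)pentanal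
Product: 22 (4R,5S)-4-[(1S,3R)-1-hydroxy-3-methyl-4-oxo-3-(triethylsilyloxy)pentyl]-5-[(Z)-3-(tert-butyldiphenylsilyloxy)-2-iodoprop-1-en-1-yl]-3-methylenedihydrofuran-2(3H)-one
Conditions: Zn dust, THF/sat. aq. NH4Cl, 0 °C → rt
Reagents that add atoms: none
Why: Barbier allylation: the allylzinc attacks the aldehyde (not the ketone) through its γ-carbon C7 anti to the C6 substituent (trans lactone), and the chair transition state with the ring-locked geometry (C6 trans to the CH2Zn carbon) should give the 7,8-anti (8S) alcohol with the exocyclic methylene in place.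

Step 13
Reactants: 22 Barbier adduct (as named in step 12)
Product: 23 bis-lactone: seven-membered (Z)-enoate lactone O8–C3(=O)–C4(CH2OSiPh2t-Bu)=C5–C6–C7–C8 fused at C6–C7 to the α-methylene-γ-butyrolactone, with the (R)-2-methyl-3-oxo-2-(triethylsilyloxy)butyl chain on C8; 6R,7R,8S,10R
Conditions: Pd(PPh3)4 (10 mol%), CO (1–3 bar), i-Pr2NEt, THF, 50 °C
Reagents that add atoms: carbon monoxide, [C-]#[O+]
Why: Palladium-catalysed carbonylative lactonization: oxidative addition to the alkenyl iodide and CO insertion give an acylpalladium that is trapped by the C8 hydroxyl; the Z geometry is retained (C3 cis to C6), C8 keeps its configuration, and CO pressure should outrun alkene insertion.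

Step 14
Reactants: 23 bis-lactone (as described in step 13)
Product: 26 (8S)-alcohol: the target skeleton with free C8–OH of 8S configuration and C15–OSiPh2t-Bu (6R,7R,8S,10R), via lithium enolate 24 (not isolated), via ring-expanded hydroxy diketone 25 (not isolated)
Conditions: LiN(SiMe3)2 (1.05 equiv), THF (0.005 M), −78 → −20 °C; then 2 M aq. HCl, THF, 0 °C → rt
Reagents that add atoms: none
Why: Proposed new method: a ring-expanding Claisen acyl transfer, the intramolecular form of the acylation of α′-silyloxy ketone enolates that leads to 3(2H)-furanones, with a lactone as acyl donor (closest known types: C-acylation of ketone lithium enolates by lactones, base-induced O→C acyl migration of the Baker–Venkataraman kind, acid cyclodehydration of α′-hydroxy-1,3-diketones). The base can enolize the C1 ketone only at C2 (C10 is quaternary), and enolate 24 reaches the lactone carbonyl C3 through a seven-membered transition state (7-exo-trig) to give an 11-oxabicyclo[4.4.1] tetrahedral alkoxide; its collapse with cleavage of C3–O8 turns the seven-membered lactone into the ten-membered carbocycle C1–C10, and the released C8 alkoxide deprotonates the new 1,3-diketone, so the diketonate makes the transfer irreversible and one equivalent of base suffices. Acid then removes the tertiary silyl group, O10 adds to the C3 carbonyl (5-exo-trig) and the hemiketal loses water to the vinylogous ester, which closes the furanone and completes the 11-oxabicyclo[6.2.1] core. No stereocentre is created: C6, C7, C8 and C10 are carried over from 23, the Z geometry of C4=C5 is inherited from the seven-membered ring, and the E geometry of C2=C3 within the large ring is dictated by the furanone. The step needs C-acylation at C3 and not conjugate addition to C5 or C13 or attack at the γ-lactone carbonyl C12; the seven-membered transition state (the others need eight-membered ones), the higher electrophilicity of the s-cis ester held in the lactone, low temperature and high dilution should secure this. In the acid stage O10 and not O8 must close onto the dicarbonyl; aqueous acid keeps hemiketals and vinylogous esters in equilibrium, so the 3(2H)-furanone, the most stabilized vinylogous ester, should be the product collected.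

Step 15
Reactants: 26 (8S)-alcohol (as described in step 14); 27 methacrylic acid
Product: 28 15-O-(tert-butyldiphenylsilyl) ether of the target (6R,7R,8R,10R)
Conditions: PPh3, diisopropyl azodicarboxylate, toluene, 0 °C → rt
Reagents that add atoms: none
Why: Mitsunobu esterification: the carboxylate displaces the activated C8 oxygen with inversion, so the acyl group is installed and C8 is corrected from S to R in one operation; no other free hydroxyl is present.

Step 16
Reactants: 28 15-O-(tert-butyldiphenylsilyl) ether of the target
Product: 29 the target, (6R,7R,8R,10R)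
Conditions: HF·pyridine, pyridine/THF, 0 °C → rt
Reagents that add atoms: none
Why: Fluoride cleavage of the primary silyl ether under buffered, non-basic conditions that leave both acrylate units, the lactone and the furanone untouched.

## Compound list

1 | (S)-lactic acid | C[C@H](O)C(=O)O | starting material
2 | (2S,5S)-2-tert-butyl-5-methyl-1,3-dioxolan-4-one | C[C@@H]1O[C@H](C(C)(C)C)OC1=O | intermediate
3 | allyl bromide | C=CCBr | starting material
4 | lithium enolate of 2 | CC1=C([O-])O[C@@H](C(C)(C)C)O1.[Li+] | intermediate
5 | (2S,5R)-5-allyl-2-tert-butyl-5-methyl-1,3-dioxolan-4-one | C=CC[C@@]1(C)O[C@H](C(C)(C)C)OC1=O | intermediate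
6 | (R)-2-hydroxy-N-methoxy-N,2-dimethylpent-4-enamide | C=CC[C@@](C)(O)C(=O)N(C)OC | intermediate
7 | (R)-N-methoxy-N,2-dimethyl-2-(triethylsilyloxy)pent-4-enamide | C=CC[C@@](C)(O[Si](CC)(CC)CC)C(=O)N(C)OC | intermediate
8 | magnesium chelate (tetrahedral adduct of 7 and MeMgBr, new centre undefined) | C=CC[C@@](C)(O[Si](CC)(CC)CC)C(C)(O[Mg]Br)N(C)OC | intermediate
9 | (R)-3-methyl-3-(triethylsilyloxy)hex-5-en-2-one | C=CC[C@@](C)(O[Si](CC)(CC)CC)C(C)=O | intermediate
10 | ozonide (1,2,4-trioxolane) of 9, epimers at the ring carbon | CC(=O)[C@](C)(O[Si](CC)(CC)CC)CC1OCOO1 | intermediate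
11 | (R)-3-methyl-4-oxo-3-(triethylsilyloxy)pentanal | CC(=O)[C@](C)(O[Si](CC)(CC)CC)CC=O | intermediate
12 | acrolein | C=CC=O | starting material
13 | tert-butyldiphenyl(prop-2-yn-1-yloxy)silane | C#CCO[Si](c1ccccc1)(c1ccccc1)C(C)(C)C | starting material
14 | lithium acetylide of 13 | [Li]C#CCO[Si](c1ccccc1)(c1ccccc1)C(C)(C)C | intermediate
15 | rac-6-(tert-butyldiphenylsilyloxy)hex-1-en-4-yn-3-ol | C=CC(O)C#CCO[Si](c1ccccc1)(c1ccccc1)C(C)(C)C | intermediate
16 | (S)-6-(tert-butyldiphenylsilyloxy)hex-1-en-4-yn-3-ol | C=C[C@H](O)C#CCO[Si](c1ccccc1)(c1ccccc1)C(C)(C)C | intermediate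
17 | cyclic sodium alkenylaluminate from 16 (Al on C4, H on C5) | C=C[C@@H]1O[Al-](OCCOC)(OCCOC)C(CO[Si](c2ccccc2)(c2ccccc2)C(C)(C)C)=C1.[Na+] | intermediate
18 | (3S,4Z)-6-(tert-butyldiphenylsilyloxy)-5-iodohexa-1,4-dien-3-ol | C=C[C@H](O)/C=C(\I)CO[Si](c1ccccc1)(c1ccccc1)C(C)(C)C | intermediate
19 | 2-(bromomethyl)acrylic acid | C=C(CBr)C(=O)O | starting material
20 | (3S,4Z)-6-(tert-butyldiphenylsilyloxy)-5-iodohexa-1,4-dien-3-yl 2-(bromomethyl)acrylate | C=C[C@H](OC(=O)C(=C)CBr)/C=C(\I)CO[Si](c1ccccc1)(c1ccccc1)C(C)(C)C | intermediate
21 | (S)-3-(bromomethyl)-5-[(Z)-3-(tert-butyldiphenylsilyloxy)-2-iodoprop-1-en-1-yl]furan-2(5H)-one | BrCC1=C[C@H](OC1=O)/C=C(\I)CO[Si](c2ccccc2)(c2ccccc2)C(C)(C)C | intermediate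
22 | (4R,5S)-4-[(1S,3R)-1-hydroxy-3-methyl-4-oxo-3-(triethylsilyloxy)pentyl]-5-[(Z)-3-(tert-butyldiphenylsilyloxy)-2-iodoprop-1-en-1-yl]-3-methylenedihydrofuran-2(3H)-one | CC(=O)[C@](C)(O[Si](CC)(CC)CC)C[C@H](O)[C@H]1C(=C)C(=O)O[C@@H]1/C=C(\I)CO[Si](c2ccccc2)(c2ccccc2)C(C)(C)C | intermediate
23 | bis-lactone (seven-membered (Z)-enoate lactone on O8 fused to the α-methylene-γ-lactone; 6R,7R,8S,10R) | CC(=O)[C@](C)(O[Si](CC)(CC)CC)C[C@@H]1OC(=O)/C(CO[Si](c3ccccc3)(c3ccccc3)C(C)(C)C)=C\[C@H]2OC(=O)C(=C)[C@H]12 | intermediate
24 | lithium enolate of 23 (C2 enolate) | C=C([O-])[C@](C)(O[Si](CC)(CC)CC)C[C@@H]1OC(=O)/C(CO[Si](c3ccccc3)(c3ccccc3)C(C)(C)C)=C\[C@H]2OC(=O)C(=C)[C@H]12.[Li+] | intermediate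
25 | ring-expanded hydroxy diketone (ten-membered 1,3-diketone, C8–OH, C10–OSiEt3; shown in the diketo form, present as lithium diketonate before the quench) | O[C@H]1C[C@@](C)(O[Si](CC)(CC)CC)C(=O)CC(=O)/C(CO[Si](c3ccccc3)(c3ccccc3)C(C)(C)C)=C\[C@H]2OC(=O)C(=C)[C@@H]21 | intermediate
26 | (8S)-alcohol (8-epimeric, 8-O-deacylated 15-O-silyl ether of the target) | O[C@H]1C[C@@]2(C)OC(=CC2=O)/C(CO[Si](c3ccccc3)(c3ccccc3)C(C)(C)C)=C\[C@H]2OC(=O)C(=C)[C@@H]21 | intermediate
27 | methacrylic acid | C=C(C)C(=O)O | starting material
28 | 15-O-(tert-butyldiphenylsilyl) ether of the target | C=C(C)C(=O)O[C@@H]1C[C@@]2(C)OC(=CC2=O)/C(CO[Si](c3ccccc3)(c3ccccc3)C(C)(C)C)=C\[C@H]2OC(=O)C(=C)[C@@H]21 | intermediate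
29 | target CNP0180483.5 | C=C(C)C(=O)O[C@@H]1C[C@@]2(C)OC(=CC2=O)/C(CO)=C\[C@H]2OC(=O)C(=C)[C@@H]21 | target

## Step count and risk

Total step count: 16. Longest linear sequence: 11 steps (steps 1–6, then 12–16); the second branch (steps 7–11) has 5 steps.

**Step 14 (key step, proposed new method).**
What may go wrong:
- The enolate may be diverted into conjugate addition to the exocyclic methylene or to C5.
- Once the C8 alkoxide is released, the γ-lactone may migrate to O8.
- In the acid stage O8 may close onto C1 in competition with O10 onto C3.

Fallback (known aldol–oxidation–cyclodehydration chemistry): it sets out from 22 and returns at 28. Mitsunobu esterification of 22 with 27 (inversion at C8) should give the methacrylate F1. Palladium-catalysed formylation of the alkenyl iodide (Pd(PPh3)4, CO, Bu3SnH) should give the (Z)-enal F2. Intramolecular aldol addition of the methyl ketone lithium enolate to the aldehyde C3 (LiN(SiMe3)2, THF, −78 °C, high dilution), which is far more electrophilic than any ester, should close the ten-membered ring as the β-hydroxy ketone F3. Dess–Martin oxidation should give the 1,3-diketone F4. 2 M HCl in THF should remove the silyl ether and cyclodehydrate to 28.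

**Step 13 (carbonylative lactonization).**
What may go wrong:
- The alkenylpalladium may insert into the exocyclic methylene (6-exo Heck cyclization) before CO insertion.
- The base may promote migration of the γ-lactone to O8.

Fallback: it sets out from 22 and returns at 23. Conjugate addition of dimethylamine to the α-methylene lactone should give the amine adduct F5, which has no alkene near the palladium centre. The same carbonylation should then give the amino bis-lactone F6. Quaternization with MeI and elimination with NaHCO3 should restore the methylene group and give 23.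

**Step 12 (Barbier allylation).**
What may go wrong:
- Erosion or reversal of the simple diastereoselection at C8, if an open or boat transition state competes with the chair.

Fallback: it sets out from 21 and 11 and returns at 28, and makes the route stereoconvergent. Any 7,8-syn adduct F7 is separated and taken through the same carbonylation to the bis-lactone F8 and through the ring expansion to the (8R)-alcohol F9. F9 is then acylated with retention (methacrylic anhydride, DMAP, Et3N) to 28.

**Step 15 (Mitsunobu esterification).**
What may go wrong: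
- Elimination of the activated C8 oxygen, or failure of the backside attack at a ring carbon flanked by C7 and the neopentyl-type C9.

Fallback: it sets out from 26 and returns at 28. Dess–Martin oxidation should give the C8 ketone F10. Reduction with NaBH4/CeCl3 at −78 °C, with hydride delivery expected from the face of H7 (anti to the C7–C11 bond), should give the (8R)-alcohol F9. Acylation with methacrylic anhydride and DMAP then gives 28.

## Further compounds

F1 | step 14 | methacrylate of 22 with inverted C8 (8R), alkenyl iodide retained | CC(=O)[C@](C)(O[Si](CC)(CC)CC)C[C@@H](OC(=O)C(C)=C)[C@H]1C(=C)C(=O)O[C@@H]1/C=C(\I)CO[Si](c2ccccc2)(c2ccccc2)C(C)(C)C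
F2 | step 14 | (Z)-enal (C3 aldehyde in place of iodine) | CC(=O)[C@](C)(O[Si](CC)(CC)CC)C[C@@H](OC(=O)C(C)=C)[C@H]1C(=C)C(=O)O[C@@H]1/C=C(\C=O)CO[Si](c2ccccc2)(c2ccccc2)C(C)(C)C
F3 | step 14 | ten-membered β-hydroxy ketone (C3–OH, epimers at C3) | C=C(C)C(=O)O[C@@H]1C[C@@](C)(O[Si](CC)(CC)CC)C(=O)CC(O)/C(CO[Si](c3ccccc3)(c3ccccc3)C(C)(C)C)=C\[C@H]2OC(=O)C(=C)[C@@H]21
F4 | step 14 | ten-membered 1,3-diketone with 8-O-methacrylate and C10–OSiEt3 | C=C(C)C(=O)O[C@@H]1C[C@@](C)(O[Si](CC)(CC)CC)C(=O)CC(=O)/C(CO[Si](c3ccccc3)(c3ccccc3)C(C)(C)C)=C\[C@H]2OC(=O)C(=C)[C@@H]21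
F5 | step 13 | dimethylamine adduct of 22 (C11 epimers) | CC(=O)[C@](C)(O[Si](CC)(CC)CC)C[C@H](O)[C@H]1C(CN(C)C)C(=O)O[C@@H]1/C=C(\I)CO[Si](c2ccccc2)(c2ccccc2)C(C)(C)C
F6 | step 13 | dimethylamine adduct of 23 (C11 epimers) | CC(=O)[C@](C)(O[Si](CC)(CC)CC)C[C@@H]1OC(=O)/C(CO[Si](c3ccccc3)(c3ccccc3)C(C)(C)C)=C\[C@H]2OC(=O)C(CN(C)C)[C@H]12
F7 | step 12 | 7,8-syn (8R) Barbier adduct, C8 epimer of 22 | CC(=O)[C@](C)(O[Si](CC)(CC)CC)C[C@@H](O)[C@H]1C(=C)C(=O)O[C@@H]1/C=C(\I)CO[Si](c2ccccc2)(c2ccccc2)C(C)(C)C
F8 | step 12 | bis-lactone with 8R configuration, C8 epimer of 23 | CC(=O)[C@](C)(O[Si](CC)(CC)CC)C[C@H]1OC(=O)/C(CO[Si](c3ccccc3)(c3ccccc3)C(C)(C)C)=C\[C@H]2OC(=O)C(=C)[C@H]12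
F9 | step 12 | (8R)-alcohol, C8 epimer of 26 | O[C@@H]1C[C@@]2(C)OC(=CC2=O)/C(CO[Si](c3ccccc3)(c3ccccc3)C(C)(C)C)=C\[C@H]2OC(=O)C(=C)[C@@H]21
F10 | step 15 | C8 ketone from 26 | O=C1C[C@@]2(C)OC(=CC2=O)/C(CO[Si](c3ccccc3)(c3ccccc3)C(C)(C)C)=C\[C@H]2OC(=O)C(=C)[C@@H]21
A1 | alternative 1 | furanone aldehyde carrying the bromomethyl butenolide (open-chain precursor of the C7–C8 Barbier closure) | O=CC[C@@]1(C)OC(=CC1=O)/C(CO[Si](c2ccccc2)(c2ccccc2)C(C)(C)C)=C\[C@H]1OC(=O)C(CBr)=C1
A2 | alternative 2 | ten-membered hydroxy ynone (C10–OH, C1=O, C2≡C3) with lactone and methacrylate in place | C=C(C)C(=O)O[C@@H]1C[C@@](C)(O)C(=O)C#C/C(CO[Si](c2ccccc2)(c2ccccc2)C(C)(C)C)=C\[C@H]2OC(=O)C(=C)[C@@H]21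
A3 | alternative 3 | 2-methyl-3-(trimethylsilyloxy)furan linked through Z-C4=C5 to the lactone bearing the C8–C9 epoxide | Cc1oc(cc1O[Si](C)(C)C)/C(CO[Si](c2ccccc2)(c2ccccc2)C(C)(C)C)=C\[C@H]3OC(=O)C(=C)[C@@H]3[C@H]4CO4
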